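**Retrosynthetic overview**

- The C5–propenyl bond is made last: target ⇐ (2R,3R)-5-bromo-dihydrobenzofuran + (E)-propenyl boronate (Suzuki–Miyaura), so the acid-sensitive styrene never meets the acid step.
- Key disconnection O1–C2: the bromo-dihydrobenzofuran ⇐ (E)-2-hydroxy-α-methylstilbene by a catalytic asymmetric 5-endo hydroalkoxylation. This one C–O ring closure sets C2 and C3 together.
- C2=C3 unit: the stilbene ⇐ 5-bromopaeonol + 3,4,5-trimethoxybenzyl chloride (Grignard addition, dehydration in the same flask).
- Ring order: both benzene rings are bought; the dihydrofuran ring is the only ring formed (step 2). No protecting groups; three steps.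

Assumption: the target is the (2R,3R)-2,3-trans isomer encoded by the SMILES, and 5-bromopaeonol (1) is taken as a catalogue compound (otherwise one step from paeonol with NBS).

**Route**

Step 1
Reactants: 1 1-(5-bromo-2-hydroxy-4-methoxyphenyl)ethan-1-one (5-bromopaeonol); 2 5-(chloromethyl)-1,2,3-trimethoxybenzene (3,4,5-trimethoxybenzyl chloride)
Product: 5 (E)-4-bromo-5-methoxy-2-[1-(3,4,5-trimethoxyphenyl)prop-1-en-2-yl]phenol, via benzylic Grignard reagent 3 (not isolated), via tertiary benzylic alcohol 4 (not isolated)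
Conditions: 2 (2.6 equiv), Mg (3 equiv, I2 cat.), 2-MeTHF, 0 °C; then 1, 0 °C → rt; then 2 M aq. HCl, 40 °C; crystallise the E isomer
Reagents that add atoms: 2 3,4,5-trimethoxybenzyl chloride, COc1cc(CCl)cc(OC)c1OC (gives the ArCH2 unit, Cl is lost)
Why: Grignard 1,2-addition to the chelated magnesium phenoxide ketone (one extra equivalent of 3 is spent on the ArOH), then E1 dehydration of the carbinol, which is benzylic to a 2-hydroxy-4-methoxyphenyl ring and ionises in mild aqueous acid, to the conjugated, thermodynamically preferred (E)-stilbene; no stereocentre survives this step.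

Step 2
Reactants: 5 (E)-4-bromo-5-methoxy-2-[1-(3,4,5-trimethoxyphenyl)prop-1-en-2-yl]phenol
Product: 6 (2R,3R)-5-bromo-6-methoxy-3-methyl-2-(3,4,5-trimethoxyphenyl)-2,3-dihydro-1-benzofuran
Conditions: the appropriate IDPi enantiomer (confined BINOL-derived imidodiphosphorimidate, 3,3'-aryl groups, P=N–SO2CF3 core; 5 mol%), 5 Å MS, cyclohexane/CHCl3 4:1, 0.02 M, 25 °C
Reagents that add atoms: none
Why: Proposed new method: enantio- and diastereoselective 5-endo hydroalkoxylation of a 2-hydroxy-α-methylstilbene by a confined strong chiral Brønsted acid. Inside the catalyst pocket the acid delivers H+ to one face of C3 (enantio-determining, gives 3R) while its conjugate base hydrogen-bonds the phenol OH, so the phenol oxygen closes onto the developing 3,4,5-trimethoxybenzylic cation at C2 in a concerted-asynchronous or tight-ion-pair event that puts the aryl group trans to the new C3 methyl (the kinetically and thermodynamically preferred 2,3-trans ring, 2R). The competing protonation at C2 gives only the tertiary o-hydroxybenzylic cation, which cannot close a ring and reverts, so it should merely interconvert the E, Z and exo-methylene isomers of 5. The closest known reactions are the IDPi-catalysed asymmetric intramolecular hydroalkoxylation of unactivated alkenes to tetrahydrofurans and the racemic strong-acid cyclisation of 2-hydroxystilbenes to 2-aryl-2,3-dihydrobenzofurans; new here are the 5-endo mode with a phenol nucleophile, the trisubstituted styrenyl alkene and the control of two stereocentres in one C–O bond-forming step.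

Step 3
Reactants: 6 (2R,3R)-5-bromo-6-methoxy-3-methyl-2-(3,4,5-trimethoxyphenyl)-2,3-dihydro-1-benzofuran; 7 4,4,5,5-tetramethyl-2-[(E)-prop-1-en-1-yl]-1,3,2-dioxaborolane ((E)-propenylboronic acid pinacol ester)
Product: 8 (2R,3R)-6-methoxy-3-methyl-5-[(E)-prop-1-en-1-yl]-2-(3,4,5-trimethoxyphenyl)-2,3-dihydro-1-benzofuran (target)
Conditions: 7 (1.5 equiv), Pd(OAc)2 (3 mol%), SPhos (6 mol%), K3PO4, toluene/H2O 10:1, 80 °C
Reagents that add atoms: 7 (E)-propenylboronic acid pinacol ester, C/C=C/B1OC(C)(C)C(C)(C)O1 (gives the propenyl group)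
Why: Suzuki–Miyaura coupling; the biarylphosphine ligand handles the electron-rich, ortho-methoxy aryl bromide, the alkenyl group transfers from boron with retention of the (E)-geometry, and the mild base leaves C2 and C3 untouched.

**Compound list**

1 | 1-(5-bromo-2-hydroxy-4-methoxyphenyl)ethan-1-one (5-bromopaeonol) | CC(=O)c1cc(Br)c(OC)cc1O | starting material
2 | 5-(chloromethyl)-1,2,3-trimethoxybenzene (3,4,5-trimethoxybenzyl chloride) | COc1cc(CCl)cc(OC)c1OC | starting material
3 | (3,4,5-trimethoxybenzyl)magnesium chloride | COc1cc(C[Mg]Cl)cc(OC)c1OC | intermediate (not isolated)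
4 | 2-(5-bromo-2-hydroxy-4-methoxyphenyl)-1-(3,4,5-trimethoxyphenyl)propan-2-ol (racemic) | CC(O)(Cc1cc(OC)c(OC)c(OC)c1)c1cc(Br)c(OC)cc1O | intermediate (not isolated)
5 | (E)-4-bromo-5-methoxy-2-[1-(3,4,5-trimethoxyphenyl)prop-1-en-2-yl]phenol | C/C(=C\c1cc(OC)c(OC)c(OC)c1)c1cc(Br)c(OC)cc1O | intermediate
6 | (2R,3R)-5-bromo-6-methoxy-3-methyl-2-(3,4,5-trimethoxyphenyl)-2,3-dihydro-1-benzofuran (2,3-trans) | Brc1cc2c(cc1OC)O[C@@H](c1cc(OC)c(OC)c(OC)c1)[C@@H]2C | intermediate
7 | 4,4,5,5-tetramethyl-2-[(E)-prop-1-en-1-yl]-1,3,2-dioxaborolane | C/C=C/B1OC(C)(C)C(C)(C)O1 | starting material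
8 | (2R,3R)-6-methoxy-3-methyl-5-[(E)-prop-1-en-1-yl]-2-(3,4,5-trimethoxyphenyl)-2,3-dihydro-1-benzofuran (2,3-trans) | C/C=C/c1cc2c(cc1OC)O[C@@H](c1cc(OC)c(OC)c(OC)c1)[C@@H]2C | target

**Step count and risks**

Total step count: 3. Longest linear sequence: 3 (1 → 5 → 6 → 8).

Steps most likely to fail, most risky first:

1. Step 2 (the proposed new reaction).
   - Risks:
     - The alkene protonates more easily at C2 than at C3; if the resulting tertiary cation is trapped intermolecularly, dimers form instead of 6.
     - The secondary benzylic cation at C2 is only moderately stabilised, so the rate may be low.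
     - Reversible ring opening could erode ee.
     - The sense of induction cannot be predicted for a new reaction. It must be assigned in the first run (X-ray with Br anomalous dispersion), and the catalyst antipode that gives (2R,3R) is then used.
   - Fallback with known chemistry, setting out from 5 and returning at 6. Brown asymmetric hydroboration–oxidation of 5 with monoisopinocampheylborane (2.5 equiv, the first equivalent being consumed by the ArOH; THF, −25 °C; then NaOH, H2O2) adds H and OH syn across the (E)-alkene with boron on the less hindered C2. This gives (1R,2R)-2-(5-bromo-2-hydroxy-4-methoxyphenyl)-1-(3,4,5-trimethoxyphenyl)propan-1-ol F4. The reagent antipode is fixed by a test run and the ee is raised by crystallisation. BF3·OEt2 (CH2Cl2, −40 °C) then ionises the benzylic alcohol and the phenol closes the ring by SN1. C3 is untouched and C2 settles into the 2,3-trans ring, giving 6.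

2. Step 1.
   - Risks: Wurtz coupling while making 3, enolisation of 1 instead of addition, and E/Z/exo-methylene mixtures after dehydration.
   - Fallback setting out from 1 and 2 and returning at 5; it replaces the benzylic Grignard by a Horner–Wadsworth–Emmons olefination. 1 is capped with MOMCl/i-Pr2NEt (CH2Cl2, 0 °C) to 1-[5-bromo-4-methoxy-2-(methoxymethoxy)phenyl]ethan-1-one F1. 2 is heated with P(OEt)3 (neat, 140 °C, Michaelis–Arbuzov) to diethyl [(3,4,5-trimethoxyphenyl)methyl]phosphonate F2. F2 with KOt-Bu (DMF, 0 → 60 °C) olefinates F1 to 1-bromo-2-methoxy-4-(methoxymethoxy)-5-[(E)-1-(3,4,5-trimethoxyphenyl)prop-1-en-2-yl]benzene F3. Aqueous HCl/THF (50 °C) removes the MOM group and gives 5.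

3. Step 3.
   - Risks: slow oxidative addition at the electron-rich, ortho-methoxy aryl bromide; protodeboronation or E/Z erosion of the alkenyl boronate.
   - Fallback setting out from 6 and returning at 8. Stille allylation (allyltributylstannane, Pd(PPh3)4, toluene, 100 °C) gives (2R,3R)-6-methoxy-3-methyl-5-(prop-2-en-1-yl)-2-(3,4,5-trimethoxyphenyl)-2,3-dihydro-1-benzofuran F5. PdCl2(MeCN)2 (CH2Cl2, rt) then moves the double bond into conjugation and gives the thermodynamic (E)-propenyl compound 8.

**Further compounds**

F1 | step 1 | 1-[5-bromo-4-methoxy-2-(methoxymethoxy)phenyl]ethan-1-one | CC(=O)c1cc(Br)c(OC)cc1OCOC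
F2 | step 1 | diethyl [(3,4,5-trimethoxyphenyl)methyl]phosphonate | CCOP(=O)(Cc1cc(OC)c(OC)c(OC)c1)OCC
F3 | step 1 | 1-bromo-2-methoxy-4-(methoxymethoxy)-5-[(E)-1-(3,4,5-trimethoxyphenyl)prop-1-en-2-yl]benzene | C/C(=C\c1cc(OC)c(OC)c(OC)c1)c1cc(Br)c(OC)cc1OCOC
F4 | step 2 | (1R,2R)-2-(5-bromo-2-hydroxy-4-methoxyphenyl)-1-(3,4,5-trimethoxyphenyl)propan-1-ol | C[C@H](c1cc(Br)c(OC)cc1O)[C@@H](O)c1cc(OC)c(OC)c(OC)c1
F5 | step 3 | (2R,3R)-6-methoxy-3-methyl-5-(prop-2-en-1-yl)-2-(3,4,5-trimethoxyphenyl)-2,3-dihydro-1-benzofuran | C=CCc1cc2c(cc1OC)O[C@@H](c1cc(OC)c(OC)c(OC)c1)[C@@H]2C
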